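## The problem

The target 13 is a cyclohexanone in which every ring carbon except C3 carries oxygen. The ring is numbered C1 (tertiary carbinol bearing the C7 benzoyloxymethyl arm), C2 (ketone), C3 (CH2), C4 (OH), C5 (OBz) and C6 (OH). The four stereocentres are 1S, 4R, 5R and 6S, with O4 and O5 cis, O5 and O6 trans, and O6 and O1 cis. C4 and C5 form a cis-diol that can be taken intact from a sugar. C5 can then control C6 by 1,2-induction during ring formation, and the C6 hydroxyl can direct the oxygen that makes C1 quaternary. The molecule is fragile towards base: the C4 hydroxyl is β to the ketone (E1cB dehydration and, further on, aromatisation), the C1 α-ketol can undergo retro-aldol cleavage of C1–C6, and the benzoates can migrate among O4, O5 and O6. The last steps therefore have to run under neutral or acidic conditions, and only one of three secondary hydroxyls may be benzoylated. The enabling feature is that the C2 ketone, C1 with its one-carbon arm C7 and the C6 carbinol become a β-hydroxy-α-methylene ketone once O1 and O7 are traced back to an exocyclic C1=C7 alkene. That is the retron of an intramolecular Morita–Baylis–Hillman reaction forming C1–C6 from a vinyl ketone and an aldehyde.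

## Retrosynthesis

**O5–benzoyl bond.** The target 13 is cut at the O5 ester to the tetraol monobenzoate 10 and benzoyl chloride 11, through the tin acetal 12. In the preferred chair of 10 (C7 equatorial), O5 is equatorial and flanked by the axial O4, which is the position a stannylene acetal of a cis-diol acylates. Placing this benzoate earlier would require O4 and O5 to be differentiated on the sugar and would give up the rigid cis-acetonide that steers the ring closure. The forward step must acylate one oxygen without base.

**Acetal C–O bonds.** 10 comes from the acetonide 9 by hydrolysis. The only demand is acid mild enough to spare the benzoate and the β-hydroxy ketone.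

**C7–O(benzoate) bond.** 9 is cut to the spiro-epoxide 7 and benzoic acid 8. Against dihydroxylation followed by acylation, the epoxide allows C1 to be set in a step that the C6 hydroxyl can direct. Regiochemistry of opening is not in doubt, because C7 is primary while C1 is quaternary and α to the carbonyl. The forward reaction must open the epoxide without base.

**C1–O and C7–O bonds.** Removing the epoxide oxygen from 7 leaves the α-methylene-β-hydroxy ketone 6. The alkene is electron-poor, so the forward step is a nucleophilic epoxidation. It must deliver oxygen to the face of C1 that carries O6.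

**C1–C6 bond (key cut).** 6 is opened between C1 and C6 to the acyclic enone–aldehyde 5. Cuts at C2–C3 or C3–C4 would need the quaternary C1 to be built on an open chain beforehand. This cut instead leaves a precursor with only the two sugar-derived stereocentres and removes the ring, the C1–C6 bond and the C6 stereocentre at once. The forward reaction must favour ring closure over intermolecular coupling of the vinyl ketone and must place O6 trans to O5.

**Oxidation level.** 5 is too sensitive to carry, so it is traced to the diol 4. Both carbonyls are to be generated in one operation, without lactol formation and without epimerising C5.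

**C1–C2 bond.** 4 is cut between the carbinol carbon and the vinyl group to the lactol 2 and vinylmagnesium bromide 3. The new carbinol configuration is irrelevant because it is oxidised.

**Acetonide.** 2 is the 3,4-acetonide of 2-deoxy-L-ribose 1. In 1 the aldehyde carbon becomes C2, the deoxy carbon becomes C3, the cis-diol carbons become C4 and C5, and the primary carbinol becomes C6. The L series is required; the D series would give the mirror-image ring. A four-carbon cis-dioxolane of the erythrose type would also map onto C3–C6, but it was set aside for three reasons:
- its terminal CH2 would have to act as a carbon electrophile next to the dioxolane;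
- the aldehyde would have to be carried as a dithioacetal, whose sulfur can displace a primary sulfonate four atoms away;
- the acidic dithioacetal C–H invites β-elimination under the organolithium that brings in the enone carbons.

## Roads not taken

**Alternative 1:** The ring is cut at C3–C4, giving the open-chain keto-aldehyde A1, a 4-C-acetyl pentose with the O5 benzoate and an O6 benzyl ether already in place. The forward key step is an amine-promoted intramolecular aldol addition of the methyl ketone carbon to the aldehyde, giving A2, which is 13 without the C7 benzoate and with benzyl on O6.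
- Merits: C1 is already quaternary, and O5 and O6 are differentiated before the ring exists. Only a primary benzoylation and a hydrogenolysis follow the ring closure. This endgame is shorter than the chosen one and needs no selective acylation of a triol; in that respect it is the better plan.
- Weak points: A1 is a branched sugar with a tertiary carbinol and two different protecting groups on neighbouring oxygens, so it needs a long preparation, and it will sit largely as cyclic hemiacetals and hemiketals. Its aldehyde is α to a benzoate, so under amine conditions it can epimerise, eliminate or pass its benzoyl group to the free hydroxyls. The new stereocentre is C4, which must end cis to O5 and axial in the product chair, while the all-equatorial epimer and the dehydrated enone are both accessible under reversible aldol conditions.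
- Comparison: the chosen plan takes C4 from the sugar, forms C6 under 1,2-induction with a weakly basic phosphine, and reaches its cyclisation substrate 5 in three steps.

**Alternative 2:** After the ring oxygens at C4–C6 are stripped back, the ring is cut at a C5=C6 double bond to the achiral triene ketone A3. The forward key step is a desymmetrising ring-closing metathesis with Mo(N-2,6-iPr2C6H3)(CHCMe2Ph)(3,3'-di-tert-butyl-5,5',6,6'-tetramethylbiphenyl-2,2'-diolate) A4, which selects one of two enantiotopic vinyl groups and gives the cyclohexenone A5.
- Merits: the quaternary carbinol, the hardest centre, is set catalytically from achiral material, and no L-sugar is needed. On that count it is more economical than the chosen plan.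
- Weak points: A5 carries none of O4, O5 or O6. The route would have to add a trans-diol across C5=C6 with the right sense relative to C1, oxygenate the unactivated C4 methylene, and degrade the remaining vinyl group to the benzoyloxymethyl arm in the presence of the ring alkene. Three stereocentres would then rest on substrate control from C1 alone, and the enantioselection on a fully substituted α-silyloxy ketone is itself unproven.
- Comparison: the chosen plan imports two of the four stereocentres, relays the other two through adjacent centres, and reaches 13 in eight steps.

**Alternative 3:** The ring is cut at C2–C3, giving the branched manno-configured 1,4-lactone A6 with a phenylsulfonyl group on the terminal carbon. The forward key step is a Dieckmann-type attack of the α-sulfonyl carbanion on the lactone carbonyl, giving the cyclic β-keto sulfone A7 and releasing the lactone oxygen (O5) as the only free hydroxyl.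
- Merits: all four stereocentres, including C1, come from the sugar, and O5 is singled out for benzoylation by the ring closure itself. This is better than the tin-mediated selection among three hydroxyls that the chosen plan relies on.
- Weak points: the carbanion sits β to the silyloxy group that becomes O4, so elimination to a vinyl sulfone competes with cyclisation. The sulfone must later be removed reductively next to an α-alkoxy ketone (C1–O) and a β-silyloxy group, both of which can be lost in the same step. A6 needs a C-branched sugar and three kinds of protecting group, so the route is long.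
- Comparison: the chosen plan uses one acetonide, has no carbanion next to a β-leaving group, and is far shorter; against that it must accept one regioselective acylation at the end.

Key step: step 4

Assumption: ring numbering C1–C7 of the target is used for all intermediates, and commercial 2-deoxy-L-ribose (1) is taken as its pyranose anomeric mixture, which reacts through the forms shown.

## Route

Step 1
Reactants: 1 2-deoxy-L-ribose
Product: 2 2-deoxy-3,4-O-isopropylidene-L-erythro-pentopyranose (anomeric mixture)
Conditions: 2-methoxypropene, PPTS (cat.), EtOAc, 0 °C → rt
Reagents that add atoms: 2-methoxypropene, C=C(C)OC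
Why: Kinetic acetonation with an enol ether takes the cis-3,4-diol of the pyranose form and leaves the anomeric hydroxyl free; this is the mirror image of a well-used D-series building block, and no stereocentre is touched.

Step 2
Reactants: 2 2-deoxy-3,4-O-isopropylidene-L-erythro-pentopyranose, 3 vinylmagnesium bromide
Product: 4 1-[(4R,5S)-5-(hydroxymethyl)-2,2-dimethyl-1,3-dioxolan-4-yl]but-3-en-2-ol (both carbinol epimers)
Conditions: 3 (3.5 equiv), THF, −20 °C → rt; aq. NH4Cl
Reagents that add atoms: none
Why: Grignard addition to a lactol through its open-chain aldehyde tautomer, with the first equivalent consumed by the hemiacetal proton; the new carbinol configuration does not matter because step 3 oxidises it.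

Step 3
Reactants: 4 1-[(4R,5S)-5-(hydroxymethyl)-2,2-dimethyl-1,3-dioxolan-4-yl]but-3-en-2-ol
Product: 5 (4R,5R)-2,2-dimethyl-5-(2-oxobut-3-en-1-yl)-1,3-dioxolane-4-carbaldehyde
Conditions: (COCl)2, DMSO, CH2Cl2, −78 °C; iPr2NEt, −78 → −30 °C; cold pH 7 buffer; used crude
Reagents that add atoms: none
Why: Double Swern oxidation; both hydroxyls are converted to alkoxysulfonium ions before base is added, so no hydroxy aldehyde is free to close to a lactol and over-oxidise, and the hindered amine at low temperature protects the epimerisable C5 centre and the β-alkoxy ketone.

Step 4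
Reactants: 5 (4R,5R)-2,2-dimethyl-5-(2-oxobut-3-en-1-yl)-1,3-dioxolane-4-carbaldehyde
Product: 6 (3aS,4R,7aR)-4-hydroxy-2,2-dimethyl-5-methylidenehexahydro-1,3-benzodioxol-6-one
Conditions: PBu3 (30 mol%), CH2Cl2/t-BuOH (4:1), 0.01 M, 0 °C → rt
Reagents that add atoms: none
Why: PBu3 adds reversibly to C7 of the vinyl ketone to give a phosphonium enolate whose α-carbon C1 attacks the C6 aldehyde; t-BuOH protonates the alkoxide, C1–H is then removed and PBu3 is expelled, which restores the enone as the exocyclic C1=C7 alkene. The closest known reaction type is the trialkylphosphine-catalysed intramolecular Morita–Baylis–Hillman reaction of enone–aldehydes. The six-membered ring closes by a 6-(enolendo)-exo-trig aldol addition, with both enolate carbons inside the ring and the aldehyde oxygen outside. C6 is the only new stereocentre and is controlled by the C5 dioxolane centre: in the chair-like transition state the forming C1–C6 bond is anti to the C5–O bond (Felkin–Anh alignment) and the aldehyde oxygen is equatorial, because the axial position would be syn-1,3-diaxial to the axial O4 of the cis-fused acetonide, so O6 ends trans to O5 on the convex face. The aldol addition is reversible before the proton shift, so the more stable trans aldolate should be the one carried through to product. The step needs ring closure to beat intermolecular Rauhut–Currier coupling of the vinyl ketone, which the six-membered closure and high dilution should secure, and it must spare the C5 stereocentre and the β-alkoxy ketone, which a weakly basic phosphine in a protic co-solvent allows.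

Step 5
Reactants: 6 (3aS,4R,7aR)-4-hydroxy-2,2-dimethyl-5-methylidenehexahydro-1,3-benzodioxol-6-one
Product: 7 (3aS,4S,5S,7aR)-4-hydroxy-2,2-dimethylhexahydrospiro[1,3-benzodioxole-5,2'-oxiran]-6-one
Conditions: t-BuOOH (3 equiv, anhydrous), n-BuLi (1.2 equiv), THF, −78 → −20 °C; aq. NH4Cl
Reagents that add atoms: tert-butyl hydroperoxide, CC(C)(C)OO
Why: Weitz–Scheffer-type nucleophilic epoxidation of an α-methylene ketone: the peroxide anion adds to C7 and the ring enolate closes onto the peroxide oxygen. Lithium bridging between the C6 hydroxyl and the peroxide, together with the acetonide blocking the concave face, places the new C1–O bond syn to O6 and sets C1. Excess hydroperoxide keeps the only base present as weak as lithium tert-butyl peroxide.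

Step 6
Reactants: 7 (3aS,4S,5S,7aR)-4-hydroxy-2,2-dimethylhexahydrospiro[1,3-benzodioxole-5,2'-oxiran]-6-one, 8 benzoic acid
Product: 9 [(3aS,4S,5S,7aR)-4,5-dihydroxy-2,2-dimethyl-6-oxohexahydro-1,3-benzodioxol-5-yl]methyl benzoate
Conditions: 8 (2 equiv), Ti(OiPr)4 (1.5 equiv), CH2Cl2, 0 °C → rt; aq. tartaric acid
Reagents that add atoms: none
Why: Titanium-assisted opening of a 2,3-epoxy alcohol by a carboxylic acid at the carbon remote from the carbinol; C7 is primary whereas C1 is quaternary and α to the carbonyl, so benzoate enters only at C7 and the C1–O bond, hence the C1 configuration, is untouched.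

Step 7
Reactants: 9 [(3aS,4S,5S,7aR)-4,5-dihydroxy-2,2-dimethyl-6-oxohexahydro-1,3-benzodioxol-5-yl]methyl benzoate
Product: 10 [(1S,2S,3R,4R)-1,2,3,4-tetrahydroxy-6-oxocyclohexyl]methyl benzoate
Conditions: TFA/H2O (9:1), CH2Cl2, 0 °C
Reagents that add atoms: none
Why: Acid hydrolysis of the cis-fused isopropylidene acetal; the benzoate, the α-ketol and the β-hydroxy ketone tolerate cold aqueous acid, whereas they would not tolerate base.

Step 8
Reactants: 10 [(1S,2S,3R,4R)-1,2,3,4-tetrahydroxy-6-oxocyclohexyl]methyl benzoate, 11 benzoyl chloride
Product: 13 [(1S,2S,3R,4R)-3-(benzoyloxy)-1,2,4-trihydroxy-6-oxocyclohexyl]methyl benzoate (CNP0127041.1), via 4,5-O-dibutylstannylene acetal 12 (not isolated)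
Conditions: Bu2SnO (1.1 equiv), MeOH, 65 °C; evaporate; then 11 (1.05 equiv), toluene, 0 °C → rt
Reagents that add atoms: dibutyltin oxide, CCCC[Sn](=O)CCCC (its tin and butyl groups stay only in 12)
Why: Regioselective acylation through a dibutylstannylene acetal, which forms on the cis-4,5-diol and activates its equatorial oxygen O5 (flanked by axial O4, as at O3 of a galactoside); O1 is tertiary and O6 is neopentyl-like. No base is present, so benzoyl migration and β-elimination of O4 are avoided.

## Compound list

1 | 2-deoxy-L-ribose (2-deoxy-L-erythro-pentose, pyranose form, anomeric mixture) | OC1C[C@@H](O)[C@@H](O)CO1 | starting material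
2 | 2-deoxy-3,4-O-isopropylidene-L-erythro-pentopyranose (anomeric mixture) | OC1C[C@H]2OC(C)(C)O[C@H]2CO1 | intermediate
3 | vinylmagnesium bromide | C=C[Mg]Br | starting material
4 | 1-[(4R,5S)-5-(hydroxymethyl)-2,2-dimethyl-1,3-dioxolan-4-yl]but-3-en-2-ol (both carbinol epimers) | C=CC(O)C[C@H]1OC(C)(C)O[C@H]1CO | intermediate
5 | (4R,5R)-2,2-dimethyl-5-(2-oxobut-3-en-1-yl)-1,3-dioxolane-4-carbaldehyde | C=CC(=O)C[C@H]1OC(C)(C)O[C@H]1C=O | intermediate
6 | (3aS,4R,7aR)-4-hydroxy-2,2-dimethyl-5-methylidenehexahydro-1,3-benzodioxol-6-one | C=C1C(=O)C[C@H]2OC(C)(C)O[C@H]2[C@@H]1O | intermediate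
7 | (3aS,4S,5S,7aR)-4-hydroxy-2,2-dimethylhexahydrospiro[1,3-benzodioxole-5,2'-oxiran]-6-one | O1C[C@]12C(=O)C[C@H]3OC(C)(C)O[C@H]3[C@@H]2O | intermediate
8 | benzoic acid | O=C(O)c1ccccc1 | starting material
9 | [(3aS,4S,5S,7aR)-4,5-dihydroxy-2,2-dimethyl-6-oxohexahydro-1,3-benzodioxol-5-yl]methyl benzoate | O=C(OC[C@@]1(O)C(=O)C[C@H]2OC(C)(C)O[C@H]2[C@@H]1O)c1ccccc1 | intermediate
10 | [(1S,2S,3R,4R)-1,2,3,4-tetrahydroxy-6-oxocyclohexyl]methyl benzoate | O=C(OC[C@@]1(O)C(=O)C[C@@H](O)[C@@H](O)[C@@H]1O)c1ccccc1 | intermediate
11 | benzoyl chloride | O=C(Cl)c1ccccc1 | starting material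
12 | 4,5-O-dibutylstannylene acetal of 10 (tin bridging O4 and O5) | O=C(OC[C@@]1(O)C(=O)C[C@H]2O[Sn](CCCC)(CCCC)O[C@H]2[C@@H]1O)c1ccccc1 | intermediate (not isolated)
13 | [(1S,2S,3R,4R)-3-(benzoyloxy)-1,2,4-trihydroxy-6-oxocyclohexyl]methyl benzoate (CNP0127041.1) | O=C(OC[C@@]1(O)C(=O)C[C@@H](O)[C@@H](OC(=O)c2ccccc2)[C@@H]1O)c1ccccc1 | target

## Step count and least certain steps

Total: 8 steps. Longest linear sequence: 8 steps, from 1 to 13.

**Step 4 (key step).** Intermolecular Rauhut–Currier-type coupling of the vinyl ketone may overtake ring closure. The cycle may also stall at the aldol zwitterion, so that slower base-type processes (epimerisation at C5, β-elimination of O4) take over. The facial selectivity at C6 may be lower than the chair analysis predicts. Fallback: the fallback sets out from 5 and separates bond formation from alkene regeneration. Me2AlSPh (from Me3Al and PhSH, CH2Cl2, −78 °C) adds its thiolate to C7, and the aluminium enolate closes onto the aldehyde to give the β-hydroxy sulfide (3aS,4R,7aR)-4-hydroxy-2,2-dimethyl-5-[(phenylsulfanyl)methyl]hexahydro-1,3-benzodioxol-6-one F1. NaIO4 in aqueous MeOH oxidises this to the sulfoxide F2, which loses benzenesulfenic acid on gentle warming in toluene through the acidic C1–H. The route is rejoined at 6.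

**Step 3.** The C5 aldehyde centre may epimerise, or O4 may be lost by β-elimination, while the amine is present during warm-up; the crude keto-aldehyde may also degrade on handling. Fallback: the fallback sets out from 4 and stages the two oxidations without amine base. MnO2 in CH2Cl2 oxidises only the allylic carbinol to the hydroxy enone 1-[(4R,5S)-5-(hydroxymethyl)-2,2-dimethyl-1,3-dioxolan-4-yl]but-3-en-2-one F3. Dess–Martin periodinane buffered with NaHCO3 then oxidises the primary alcohol, and the route is rejoined at 5.

**Step 5.** Facial selectivity at C1 may be poor if lithium bridging is weak. The basic medium may also trigger β-elimination of O4 or addition–elimination at C6. Fallback: the fallback sets out from 6 and replaces the epoxide by a hydrogen-bond-directed dihydroxylation. Stoichiometric OsO4·TMEDA in CH2Cl2 at −78 °C, followed by cleavage of the osmate ester with aqueous Na2SO3, gives the syn triol (3aS,4S,5S,7aR)-4,5-dihydroxy-5-(hydroxymethyl)-2,2-dimethylhexahydro-1,3-benzodioxol-6-one F4. Its primary hydroxyl is benzoylated with 11 and 2,4,6-collidine at −40 °C, and the route is rejoined at 9, bypassing 7.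

**Step 8.** Acylation may spread to O6, which is also equatorial, or to O4, and the benzoyl group may migrate during work-up. Fallback: the fallback sets out from 9 and blocks O6 before the diol is unveiled.
- TBSOTf and 2,6-lutidine at −78 °C silylate the secondary C6 hydroxyl to give the C6 O-tert-butyldimethylsilyl ether of 9 F5.
- Aqueous acetic acid removes the acetonide to give the 4,5-diol F6.
- Bu2SnO followed by 11 can now form a tin acetal only across O4 and O5, and gives the O5 benzoate F7.
- HF·pyridine in THF removes the silyl group, and the route is rejoined at 13.

## Further compounds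

F1 | step 4 | (3aS,4R,7aR)-4-hydroxy-2,2-dimethyl-5-[(phenylsulfanyl)methyl]hexahydro-1,3-benzodioxol-6-one (C5 epimers) | O=C1C[C@H]2OC(C)(C)O[C@H]2[C@H](O)C1CSc1ccccc1
F2 | step 4 | sulfoxide of F1 (mixture at sulfur and C5) | O=C1C[C@H]2OC(C)(C)O[C@H]2[C@H](O)C1CS(=O)c1ccccc1
F3 | step 3 | 1-[(4R,5S)-5-(hydroxymethyl)-2,2-dimethyl-1,3-dioxolan-4-yl]but-3-en-2-one | C=CC(=O)C[C@H]1OC(C)(C)O[C@H]1CO
F4 | step 5 | (3aS,4S,5S,7aR)-4,5-dihydroxy-5-(hydroxymethyl)-2,2-dimethylhexahydro-1,3-benzodioxol-6-one | OC[C@@]1(O)C(=O)C[C@H]2OC(C)(C)O[C@H]2[C@@H]1O
F5 | step 8 | C6 O-tert-butyldimethylsilyl ether of 9 | O=C(OC[C@@]1(O)C(=O)C[C@H]2OC(C)(C)O[C@H]2[C@@H]1O[Si](C)(C)C(C)(C)C)c1ccccc1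
F6 | step 8 | C6 O-tert-butyldimethylsilyl ether of 10 | O=C(OC[C@@]1(O)C(=O)C[C@@H](O)[C@@H](O)[C@@H]1O[Si](C)(C)C(C)(C)C)c1ccccc1
F7 | step 8 | C6 O-tert-butyldimethylsilyl ether of 13 | O=C(OC[C@@]1(O)C(=O)C[C@@H](O)[C@@H](OC(=O)c2ccccc2)[C@@H]1O[Si](C)(C)C(C)(C)C)c1ccccc1
A1 | alternative 1 | aldehydo-4-C-acetyl-2-O-benzoyl-3-O-benzylpentose (open-chain keto-aldehyde) | CC(=O)[C@](O)(CO)[C@@H](OCc1ccccc1)[C@H](OC(=O)c1ccccc1)C=O
A2 | alternative 1 | 13 lacking the C7 benzoate and carrying a benzyl ether on O6 | OC[C@@]1(O)C(=O)C[C@@H](O)[C@@H](OC(=O)c2ccccc2)[C@@H]1OCc1ccccc1
A3 | alternative 2 | 3-ethenyl-3-(triethylsilyloxy)octa-1,7-dien-4-one | C=CC(O[Si](CC)(CC)CC)(C=C)C(=O)CCC=C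
A4 | alternative 2 | Mo(N-2,6-iPr2C6H3)(CHCMe2Ph)(3,3'-di-tert-butyl-5,5',6,6'-tetramethylbiphenyl-2,2'-diolate), one atropisomer of the diolate | CC(C)c1cccc(C(C)C)c1N=[Mo]1(=CC(C)(C)c2ccccc2)Oc2c(C(C)(C)C)cc(C)c(C)c2-c2c(C)c(C)cc(C(C)(C)C)c2O1
A5 | alternative 2 | 2-(triethylsilyloxy)-2-vinylcyclohex-3-en-1-one, single enantiomer | C=C[C@@]1(O[Si](CC)(CC)CC)C(=O)CCC=C1
A6 | alternative 3 | 5-O-(tert-butyldimethylsilyl)-2-C-[(tert-butyldimethylsilyloxy)methyl]-6-deoxy-2,3-O-isopropylidene-6-(phenylsulfonyl)-manno-hexono-1,4-lactone | CC1(C)O[C@H]2[C@@H]([C@H](O[Si](C)(C)C(C)(C)C)CS(=O)(=O)c3ccccc3)OC(=O)[C@@]2(CO[Si](C)(C)C(C)(C)C)O1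
A7 | alternative 3 | cyclic β-keto sulfone: 2-(phenylsulfonyl)cyclohexanone with 3-silyloxy, 4-hydroxy, 5,6-acetonide and 6-(silyloxymethyl) groups | CC1(C)O[C@H]2[C@H](O)[C@H](O[Si](C)(C)C(C)(C)C)[C@@H](S(=O)(=O)c3ccccc3)C(=O)[C@@]2(CO[Si](C)(C)C(C)(C)C)O1
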